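## Structural features

The target is a 3-methoxyflavone. Ring A (C4a to C8a) is a phloroglucinol ring fused through O1/C8a and C4a/C4 to the γ-pyrone ring C, which carries the 3-OMe and, at C2, ring B (4-methoxyphenyl). Ring A is pentasubstituted: C5–OH (hydrogen-bonded to C4=O), C6–H, C7–OH and, at C8, a 1-(4-hydroxyphenyl)ethyl group. The only stereocentre is the methine Cα of that group. It is (R) (CIP order C8 > C1″ of the hydroxyphenyl ring > CH3 > H) and is a 1,1-diarylethane centre with no heteroatom on it. The C8–Cα bond is a Friedel–Crafts bond between a phloroglucinol ring and a 4-oxybenzyl cation, so strong acid can break it or move the side chain from C8 to C6 (also through Wessely–Moser ring opening of the 5-hydroxyflavone). The two methyl ethers (4′-OMe and the enol-type 3-OMe) must survive while three phenols are set free. The real difficulty is twofold: one configuration at Cα, and the side chain at C8 and not at the similar C6. The key step exploits the four-atom array O1–C8a–C8–Cα. While O1 is still a free phenol this array is a latent ortho-quinone methide, so ring A can be dearomatised briefly, Cα made trigonal and then reduced under catalyst control. The same analysis lets Cα be the former carbonyl carbon of an aryl methyl ketone, so the acetyl group of a phloroacetophenone becomes the C8 side chain and not, as usual, C4.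

## Logic of the disconnections

15 from 14. The three O–CH2Ph bonds (O5, O7, O4″) are cut. Benzyl is chosen because neutral hydrogenolysis leaves both methyl ethers and never exposes the acid-labile C8–Cα bond of the free 5-hydroxyflavone to acid. The forward step must not reduce C2=C3.

14 from 11 and 12. Ring C is opened at O1–C2 and C2–C3. Ring B and C2 arrive as one acyl unit and the 3-OMe is already in 11. Compound 11 has a single free hydroxyl, lying between the carbon that bears the side chain and the carbon that bears the acyl group, so ring closure can only give the 8-substituted chromenone. The forward step needs acyl transfer at a hindered phenol and a dehydration mild enough to spare Cα.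

11 from 8 and 9. The aryl–acyl bond C4a–C4 is cut, which leaves a bromine at the future C4a. This keeps the ring-C carbonyl out of the key step, where it would tie up the phenol in a hydrogen bond and would not survive the organomagnesium step before it. The forward step is a halogen–metal exchange on a free phenol that must not disturb Cα.

8 from 6 through 7 (key disconnection). The Cα–H bond is cut. Going back, the stereocentre disappears into the trigonal carbon of 7, and 7 is a tautomer of the achiral 6. The forward step must deliver hydride to one face of Cα.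

6 from 3 and 4 through 5. The Cα–C1″ bond is cut, so Cα is the acetyl carbonyl carbon of 3 and the methyl group is the acetyl methyl. Both aryl–Cα bonds are thus in place without any C–C bond formation at a crowded ring position. The forward addition must outrun enolisation.

3 from 2, and 2 from 1. The C–Br bond and two O–benzyl bonds are cut, back to a C2-symmetric, commercial ketone in which the three ring positions are not yet differentiated. The forward steps need bromination beside the one free, chelated hydroxyl and benzylation that leaves that hydroxyl untouched.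

## Other disconnections considered

Alternative 1: (the first that comes to mind) cut C8–Cα on the finished flavonol. The forward step is an acid-mediated Friedel–Crafts benzylation of 5,7-dihydroxy-3-methoxy-2-(4-methoxyphenyl)chromen-4-one A1 with 4-(1-hydroxyethyl)phenol A2 through its para-quinone methide. A1 is nucleophilic at both C6 and C8, so the 6-isomer A3 is expected alongside 15. The alkylation is reversible under the acid that drives it, so any kinetic preference would drift. The two faces of the small cation differ only by CH3 against H, and a chiral acid would be bound far from the bond being formed. The chosen plan fixes C8 by construction and sets Cα inside a hydrogen-bonded complex anchored at the neighbouring oxygen.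

Alternative 2: cut the same C8–Cα bond, but stereoconvergently. The forward step is a nickel-catalysed enantioconvergent reductive coupling (NiBr2·diglyme, chiral bis(oxazoline), Mn) of the 8-iodoflavone A4 with racemic 1-(benzyloxy)-4-(1-chloroethyl)benzene A5, giving 14 directly. The aryl–nickel intermediate from A4 would carry oxygen substituents on both ortho carbons, which should slow radical capture and reductive elimination. The enantio-determining organisation in this reaction class rests on unhindered aryl partners. A5 ionises easily and opens a racemic background path, and the chromenone is a Michael acceptor under reducing metal. The route is short but its single hard step has no feature of the substrate working for it, whereas the chosen key step uses the O1 phenol as a built-in anchor.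

Alternative 3: cut Cα–C1″ inside a temporary lactone ring. The forward step is a Hayashi–Miyaura conjugate arylation of 5,7-bis(benzyloxy)coumarin A6 with [4-(benzyloxy)phenyl]boronic acid A7 (Rh(acac)(C2H4)2, (R)-SEGPHOS), giving the 4-arylchroman-2-one A8. Lactone opening and hydrodecarboxylation would turn C3 into the methyl group and give phenol A9. The peri 5-benzyloxy group of A6 shields the β-carbon that the aryl–rhodium species must reach, and one carbon has to be excised at the cost of two extra steps. A9 also has no handle at the future C4a, so the ring-C ketone would have to be installed by electrophilic acylation under acid on the most acid-labile intermediate. The chosen plan needs no excision and carries a bromine as the C4a handle through the key step.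

Key step: step 4

Assumption: the (R)-configured phosphoric acid named in step 4 is taken to deliver (R)-8. The antipodal catalyst is equally available, and the sense of induction has to be assigned on the first batch.

Assumption: reagent 4 is bought as a 1.0 M solution in THF.

## Route

Step 1
Reactants: 1 1-(2,4,6-trihydroxyphenyl)ethan-1-one
Product: 2 1-[2,4-bis(benzyloxy)-6-hydroxyphenyl]ethan-1-one
Conditions: BnBr (2.05 equiv), K2CO3 (2.2 equiv), DMF, rt to 60 °C
Reagents that add atoms: benzyl bromide, BrCc1ccccc1
Why: Williamson etherification; the para hydroxyl and one ortho hydroxyl are alkylated, while the second ortho hydroxyl is held in a six-membered hydrogen bond to the carbonyl and should stay free (the usual selectivity for 2,4,6-trihydroxyaryl ketones); this free hydroxyl is the future O1.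

Step 2
Reactants: 2 1-[2,4-bis(benzyloxy)-6-hydroxyphenyl]ethan-1-one
Product: 3 1-[4,6-bis(benzyloxy)-3-bromo-2-hydroxyphenyl]ethan-1-one
Conditions: N-bromosuccinimide (1.0 equiv), MeCN, 0 °C, dark
Reagents that add atoms: N-bromosuccinimide, O=C1CCC(=O)N1Br
Why: Electrophilic aromatic bromination; the free phenol directs to its own ortho carbon, which is also para to a benzyloxy group and less crowded than the carbon between the two benzyloxy groups, and one equivalent at 0 °C limits dibromination; the bromine marks the future C4a.

Step 3
Reactants: 3 1-[4,6-bis(benzyloxy)-3-bromo-2-hydroxyphenyl]ethan-1-one; 4 [4-(benzyloxy)phenyl]magnesium bromide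
Product: 6 3,5-bis(benzyloxy)-2-{1-[4-(benzyloxy)phenyl]ethenyl}-6-bromophenol, via racemic tertiary carbinol 5 (not isolated)
Conditions: 4 (3.0 equiv), LaCl3·2LiCl (1.0 equiv), THF, 0 °C to rt; 1 M HCl, 0 °C; then pyridinium p-toluenesulfonate (5 mol %), toluene, 40 °C
Reagents that add atoms: none
Why: 1,2-Addition of an aryl Grignard reagent to a 2-hydroxyaryl methyl ketone (the first equivalent makes the magnesium phenoxide, whose chelate activates the carbonyl, and the lanthanum salt should suppress enolisation); the doubly benzylic, oxygen-stabilised carbinol 5 should lose water by E1 elimination to the 1,1-diarylethene 6, and the aryl bromide is inert to the Grignard reagent at this temperature.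

Step 4
Reactants: 6 3,5-bis(benzyloxy)-2-{1-[4-(benzyloxy)phenyl]ethenyl}-6-bromophenol
Product: 8 3,5-bis(benzyloxy)-2-{(1R)-1-[4-(benzyloxy)phenyl]ethyl}-6-bromophenol, via ortho-quinone methide 7 (not isolated)
Conditions: (R)-3,3′-bis(2,4,6-triisopropylphenyl)-1,1′-binaphthyl-2,2′-diyl hydrogen phosphate (5 mol %), diethyl 2,6-dimethyl-1,4-dihydropyridine-3,5-dicarboxylate (1.3 equiv), toluene, 25 to 40 °C, N2, dark
Reagents that add atoms: none
Why: The chiral phosphoric acid protonates the terminal CH2 of 6 to a benzylic cation stabilised by the ortho hydroxyl, the ortho and para benzyloxy groups of ring A and the 4-benzyloxyphenyl ring, and loss of the phenolic proton to the phosphate gives the ortho-quinone methide 7, in which ring A is dearomatised and Cα is trigonal. In a ternary hydrogen-bonded complex (P–OH to the carbonyl oxygen of 7, P=O to the N–H of the dihydropyridine) hydride is transferred to Cα and ring A rearomatises, which makes the step irreversible. The closest known reaction type is the chiral-phosphoric-acid-catalysed transfer hydrogenation of 2-(1-arylvinyl)phenols to 1,1-diarylethanes through ortho-quinone methides. No ring is closed. The single new stereocentre Cα is controlled by the catalyst, whose 3,3′-aryl groups shield one face of the exocyclic C=C of bound 7. The E and Z forms of 7 should interconvert through the cation by rotation about the ring–Cα bond faster than hydride transfer, so both funnel into one product (Curtin–Hammett). The step needs enantiofacial selectivity and an ortho- rather than para-quinone methide pathway, and the substrate secures the second because its only free hydroxyl is the future O1 next to the alkene-bearing carbon, while the 4-benzyloxyphenyl ring cannot form a quinone methide. Product 8 has no alkene and cannot re-ionise under the weak acid, so its configuration should not erode, and the aryl bromide and benzyl ethers are untouched.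

Step 5
Reactants: 8 3,5-bis(benzyloxy)-2-{(1R)-1-[4-(benzyloxy)phenyl]ethyl}-6-bromophenol; 9 N,2-dimethoxy-N-methylacetamide
Product: 11 1-[4,6-bis(benzyloxy)-3-{(1R)-1-[4-(benzyloxy)phenyl]ethyl}-2-hydroxyphenyl]-2-methoxyethan-1-one, via dilithiated phenol 10 (not isolated)
Conditions: n-BuLi (2.2 equiv), THF, −78 °C; 9 (1.5 equiv), −78 to 0 °C; 1 M HCl, 0 °C
Reagents that add atoms: none
Why: Bromine–lithium exchange on the lithium phenoxide (the first equivalent removes the OH proton), then acylation of the aryllithium with a Weinreb amide, whose chelated tetrahedral intermediate prevents over-addition; at −78 °C exchange should be faster than lithiation of the benzyl ethers, and the hindered diarylmethine C–H is not deprotonated, so Cα keeps its configuration.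

Step 6
Reactants: 11 1-[4,6-bis(benzyloxy)-3-{(1R)-1-[4-(benzyloxy)phenyl]ethyl}-2-hydroxyphenyl]-2-methoxyethan-1-one; 12 4-methoxybenzoyl chloride
Product: 14 5,7-bis(benzyloxy)-8-{(1R)-1-[4-(benzyloxy)phenyl]ethyl}-3-methoxy-2-(4-methoxyphenyl)-4H-chromen-4-one, via 1,3-diketone 13 (not isolated)
Conditions: LiN(SiMe3)2 (3.3 equiv), THF, −78 to −10 °C; 12 (1.05 equiv), −78 °C to rt; 1 M HCl work-up; then p-TsOH·H2O (10 mol %), toluene, 80 °C
Reagents that add atoms: none
Why: Baker–Venkataraman sequence in its direct form: the phenoxide/enolate dianion of 11 is aroylated on carbon (or on oxygen with acyl shift in situ) to the 1,3-diketone 13, whose only phenol adds to the aryl ketone (6-exo-trig) and loses water under catalytic acid to the chromen-4-one. Because 11 has one free hydroxyl, flanked by the side-chain carbon and the acyl carbon, only the 8-substituted ring system can form; the acid is catalytic and weak so as not to protonate ring A at C8.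

Step 7
Reactants: 14 5,7-bis(benzyloxy)-8-{(1R)-1-[4-(benzyloxy)phenyl]ethyl}-3-methoxy-2-(4-methoxyphenyl)-4H-chromen-4-one
Product: 15 5,7-dihydroxy-8-[(1R)-1-(4-hydroxyphenyl)ethyl]-3-methoxy-2-(4-methoxyphenyl)-4H-chromen-4-one
Conditions: H2 (1 atm), palladium on carbon (10% Pd/C), EtOAc–MeOH 1:1, rt
Reagents that add atoms: none
Why: Hydrogenolysis of three aryl benzyl ethers under neutral conditions; the methyl ethers, the tetrasubstituted C2=C3 of the chromenone and the Cα–aryl bonds should not be cleaved, and no acid is present that could cause dealkylation or Wessely–Moser isomerisation.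

## Compound list

1 | 1-(2,4,6-trihydroxyphenyl)ethan-1-one | CC(=O)c1c(O)cc(O)cc1O | starting material
2 | 1-[2,4-bis(benzyloxy)-6-hydroxyphenyl]ethan-1-one | CC(=O)c1c(O)cc(OCc2ccccc2)cc1OCc1ccccc1 | intermediate
3 | 1-[4,6-bis(benzyloxy)-3-bromo-2-hydroxyphenyl]ethan-1-one | CC(=O)c1c(O)c(Br)c(OCc2ccccc2)cc1OCc1ccccc1 | intermediate
4 | [4-(benzyloxy)phenyl]magnesium bromide | Br[Mg]c1ccc(OCc2ccccc2)cc1 | starting material
5 | 3,5-bis(benzyloxy)-2-{1-[4-(benzyloxy)phenyl]-1-hydroxyethyl}-6-bromophenol (racemic) | CC(O)(c1ccc(OCc2ccccc2)cc1)c1c(O)c(Br)c(OCc2ccccc2)cc1OCc1ccccc1 | intermediate (not isolated)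
6 | 3,5-bis(benzyloxy)-2-{1-[4-(benzyloxy)phenyl]ethenyl}-6-bromophenol | C=C(c1ccc(OCc2ccccc2)cc1)c1c(O)c(Br)c(OCc2ccccc2)cc1OCc1ccccc1 | intermediate
7 | 3,5-bis(benzyloxy)-6-{1-[4-(benzyloxy)phenyl]ethylidene}-2-bromocyclohexa-2,4-dien-1-one (E/Z mixture) | CC(c1ccc(OCc2ccccc2)cc1)=C1C(=O)C(Br)=C(OCc2ccccc2)C=C1OCc1ccccc1 | intermediate (not isolated)
8 | 3,5-bis(benzyloxy)-2-{(1R)-1-[4-(benzyloxy)phenyl]ethyl}-6-bromophenol | Oc1c(Br)c(OCc2ccccc2)cc(OCc2ccccc2)c1[C@H](C)c1ccc(OCc2ccccc2)cc1 | intermediate
9 | N,2-dimethoxy-N-methylacetamide | COCC(=O)N(C)OC | starting material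
10 | lithium 3,5-bis(benzyloxy)-2-{(1R)-1-[4-(benzyloxy)phenyl]ethyl}-6-lithiophenolate | [Li]Oc1c([Li])c(OCc2ccccc2)cc(OCc2ccccc2)c1[C@H](C)c1ccc(OCc2ccccc2)cc1 | intermediate (not isolated)
11 | 1-[4,6-bis(benzyloxy)-3-{(1R)-1-[4-(benzyloxy)phenyl]ethyl}-2-hydroxyphenyl]-2-methoxyethan-1-one | COCC(=O)c1c(O)c([C@H](C)c2ccc(OCc3ccccc3)cc2)c(OCc2ccccc2)cc1OCc1ccccc1 | intermediate
12 | 4-methoxybenzoyl chloride | COc1ccc(C(Cl)=O)cc1 | starting material
13 | 1-[4,6-bis(benzyloxy)-3-{(1R)-1-[4-(benzyloxy)phenyl]ethyl}-2-hydroxyphenyl]-2-methoxy-3-(4-methoxyphenyl)propane-1,3-dione (C2 epimers and enol forms) | COc1ccc(C(=O)C(OC)C(=O)c2c(O)c([C@H](C)c3ccc(OCc4ccccc4)cc3)c(OCc3ccccc3)cc2OCc2ccccc2)cc1 | intermediate (not isolated)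
14 | 5,7-bis(benzyloxy)-8-{(1R)-1-[4-(benzyloxy)phenyl]ethyl}-3-methoxy-2-(4-methoxyphenyl)-4H-chromen-4-one | COc1ccc(-c2oc3c([C@H](C)c4ccc(OCc5ccccc5)cc4)c(OCc4ccccc4)cc(OCc4ccccc4)c3c(=O)c2OC)cc1 | intermediate
15 | 5,7-dihydroxy-8-[(1R)-1-(4-hydroxyphenyl)ethyl]-3-methoxy-2-(4-methoxyphenyl)-4H-chromen-4-one | COc1ccc(-c2oc3c([C@H](C)c4ccc(O)cc4)c(O)cc(O)c3c(=O)c2OC)cc1 | target

## Step count and least certain steps

Total step count: 7. Longest linear sequence: 7 steps (1 to 15).

Step 4 (key step). What may go wrong is poor facial discrimination. The quinone methide is flanked on both sides (carbonyl and bromine on one, a benzyloxy group on the other), so neither geometry may be clearly preferred in the catalyst-bound state, and the bromine beside the carbonyl oxygen may loosen the hydrogen bond to the phosphate. Oligomerisation by hetero-Diels–Alder reaction of the quinone methide with unreacted alkene may compete. Fallback, setting out from 6: ionic hydrogenation (Et3SiH, CF3CO2H, CH2Cl2, −40 °C) through the same cation gives racemic 3,5-bis(benzyloxy)-2-{1-[4-(benzyloxy)phenyl]ethyl}-6-bromophenol F1. Preparative chromatography on a chiral stationary phase then separates the enantiomers, the (S)-enantiomer F2 is set aside, and the route is rejoined at 8.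

Step 3. What may go wrong is enolisation of the hindered, chelated methyl ketone by the basic aryl Grignard reagent in place of addition, which returns 3 on work-up. Fallback, setting out from 3, replaces carbonyl addition by cross-coupling. Silylation (t-BuMe2SiOTf, 2,6-lutidine) gives 1-[4,6-bis(benzyloxy)-3-bromo-2-(tert-butyldimethylsilyloxy)phenyl]ethan-1-one F3. Enol triflation (KN(SiMe3)2, PhNTf2, THF, −78 °C) gives the 1-arylvinyl triflate F4. Suzuki–Miyaura coupling with [4-(benzyloxy)phenyl]boronic acid (Pd(PPh3)4, K3PO4, dioxane–water, 60 °C; the vinyl triflate should react before the crowded aryl bromide) gives the silyl ether of the diarylethene F5. Bu4NF then returns the route to 6.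

Step 5. What may go wrong is protonation of the hindered aryllithium before it is acylated, or α-lithiation and Wittig rearrangement of a benzyl ether in competition with the exchange. Fallback, setting out from 8, avoids organolithium chemistry. Stille coupling with tributyl(1-ethoxyvinyl)stannane (Pd(PPh3)4, toluene, 100 °C; then 1 M HCl) gives 1-[4,6-bis(benzyloxy)-3-{(1R)-1-[4-(benzyloxy)phenyl]ethyl}-2-hydroxyphenyl]ethan-1-one F6. Reaction with 12 under the conditions of step 6 gives the 3-unsubstituted flavone F7. Epoxidation of C2=C3 with dimethyldioxirane and opening with catalytic p-TsOH gives the flavonol F8, and MeI with K2CO3 in acetone rejoins the route at 14.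

Step 6. What may go wrong is ipso-protonation of ring A at C8 during the acid dehydration, with loss or migration of the side chain, and slow acyl transfer at the phenol, which has substituents on both ortho carbons. Fallback, setting out from 11, is a one-pot thermal Allan–Robinson condensation (4-methoxybenzoic anhydride, potassium 4-methoxybenzoate, 170 °C; then brief KOH in MeOH). Ring closure is buffered by carboxylate and no strong acid meets the C8–Cα bond. The route is rejoined at 14 and no new compound arises (F0).

## Further compounds

F1 | step 4 | 3,5-bis(benzyloxy)-2-{1-[4-(benzyloxy)phenyl]ethyl}-6-bromophenol (racemic) | CC(c1ccc(OCc2ccccc2)cc1)c1c(O)c(Br)c(OCc2ccccc2)cc1OCc1ccccc1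
F2 | step 4 | 3,5-bis(benzyloxy)-2-{(1S)-1-[4-(benzyloxy)phenyl]ethyl}-6-bromophenol | Oc1c(Br)c(OCc2ccccc2)cc(OCc2ccccc2)c1[C@@H](C)c1ccc(OCc2ccccc2)cc1
F3 | step 3 | 1-[4,6-bis(benzyloxy)-3-bromo-2-(tert-butyldimethylsilyloxy)phenyl]ethan-1-one | CC(=O)c1c(O[Si](C)(C)C(C)(C)C)c(Br)c(OCc2ccccc2)cc1OCc1ccccc1
F4 | step 3 | 1-[4,6-bis(benzyloxy)-3-bromo-2-(tert-butyldimethylsilyloxy)phenyl]ethenyl trifluoromethanesulfonate | C=C(OS(=O)(=O)C(F)(F)F)c1c(O[Si](C)(C)C(C)(C)C)c(Br)c(OCc2ccccc2)cc1OCc1ccccc1
F5 | step 3 | [3,5-bis(benzyloxy)-2-{1-[4-(benzyloxy)phenyl]ethenyl}-6-bromophenoxy](tert-butyl)dimethylsilane | C=C(c1ccc(OCc2ccccc2)cc1)c1c(O[Si](C)(C)C(C)(C)C)c(Br)c(OCc2ccccc2)cc1OCc1ccccc1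
F6 | step 5 | 1-[4,6-bis(benzyloxy)-3-{(1R)-1-[4-(benzyloxy)phenyl]ethyl}-2-hydroxyphenyl]ethan-1-one | CC(=O)c1c(O)c([C@H](C)c2ccc(OCc3ccccc3)cc2)c(OCc2ccccc2)cc1OCc1ccccc1
F7 | step 5 | 5,7-bis(benzyloxy)-8-{(1R)-1-[4-(benzyloxy)phenyl]ethyl}-2-(4-methoxyphenyl)-4H-chromen-4-one | COc1ccc(-c2cc(=O)c3c(OCc4ccccc4)cc(OCc4ccccc4)c([C@H](C)c4ccc(OCc5ccccc5)cc4)c3o2)cc1
F8 | step 5 | 5,7-bis(benzyloxy)-8-{(1R)-1-[4-(benzyloxy)phenyl]ethyl}-3-hydroxy-2-(4-methoxyphenyl)-4H-chromen-4-one | COc1ccc(-c2oc3c([C@H](C)c4ccc(OCc5ccccc5)cc4)c(OCc4ccccc4)cc(OCc4ccccc4)c3c(=O)c2O)cc1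
F0 | step 6 | none | none
A1 | alternative 1 | 5,7-dihydroxy-3-methoxy-2-(4-methoxyphenyl)-4H-chromen-4-one | COc1ccc(-c2oc3cc(O)cc(O)c3c(=O)c2OC)cc1
A2 | alternative 1 | 4-(1-hydroxyethyl)phenol (racemic) | CC(O)c1ccc(O)cc1
A3 | alternative 1 | 5,7-dihydroxy-6-[1-(4-hydroxyphenyl)ethyl]-3-methoxy-2-(4-methoxyphenyl)-4H-chromen-4-one (configuration undefined) | COc1ccc(-c2oc3cc(O)c(C(C)c4ccc(O)cc4)c(O)c3c(=O)c2OC)cc1
A4 | alternative 2 | 5,7-bis(benzyloxy)-8-iodo-3-methoxy-2-(4-methoxyphenyl)-4H-chromen-4-one | COc1ccc(-c2oc3c(I)c(OCc4ccccc4)cc(OCc4ccccc4)c3c(=O)c2OC)cc1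
A5 | alternative 2 | 1-(benzyloxy)-4-(1-chloroethyl)benzene (racemic) | CC(Cl)c1ccc(OCc2ccccc2)cc1
A6 | alternative 3 | 5,7-bis(benzyloxy)-2H-chromen-2-one | O=c1ccc2c(OCc3ccccc3)cc(OCc3ccccc3)cc2o1
A7 | alternative 3 | [4-(benzyloxy)phenyl]boronic acid | OB(O)c1ccc(OCc2ccccc2)cc1
A8 | alternative 3 | (4R)-5,7-bis(benzyloxy)-4-[4-(benzyloxy)phenyl]chroman-2-one | O=C1C[C@H](c2ccc(OCc3ccccc3)cc2)c2c(OCc3ccccc3)cc(OCc3ccccc3)cc2O1
A9 | alternative 3 | 3,5-bis(benzyloxy)-2-{(1R)-1-[4-(benzyloxy)phenyl]ethyl}phenol | Oc1cc(OCc2ccccc2)cc(OCc2ccccc2)c1[C@H](C)c1ccc(OCc2ccccc2)cc1
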